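The tetracosanoyl chain is cut at its C11–C12 bond (C1 = ester carbonyl), a link between two unactivated CH2 carbons of like polarity, remote from the ester group and the phenyl ring and without any handle. Each carbon is therefore unmasked as a primary radical, born from a carboxylic acid one carbon longer: C12 from myristic acid, C11 from the mono(2-phenylethyl) ester of dodecanedioic acid. A mixed Kolbe electrolysis expels both carboxyl carbons as CO2 and joins the C13 and C11 halves in one operation. Because the precursor half ester already carries the phenethyl group, the coupling product is the target itself.

Key step: step 2

Remark: the acyl chain is numbered from the ester carbonyl (C1) to the terminal methyl (C24). The target has no stereocentre, so no stereocontrol is needed. The route has only two steps, so the risk ranking at the end covers both.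

Step 1
Reactants: 1 dodecanedioic acid, 2 2-phenylethanol
Product: 3 12-oxo-12-(2-phenylethoxy)dodecanoic acid (mono(2-phenylethyl) dodecanedioate)
Conditions: 1 (ca. 3 equiv), 2 (1 equiv), p-TsOH·H2O (cat.), toluene, reflux, Dean–Stark
Reagents that add atoms: none
Why: Fischer esterification with azeotropic removal of water; the two carboxyl groups of 1 are equivalent and independent, so the excess of diacid biases the statistical outcome toward the half ester, unreacted 1 should crystallise from the cold toluene for re-use, and the acidic half ester is parted from neutral material by chromatography.

Step 2
Reactants: 3 12-oxo-12-(2-phenylethoxy)dodecanoic acid, 4 tetradecanoic acid (myristic acid)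
Product: 7 2-phenylethyl tetracosanoate, via tridecyl radical 5 (not isolated), via 11-oxo-11-(2-phenylethoxy)undecyl radical 6 (not isolated)
Conditions: undivided cell, smooth Pt anode and Pt cathode, constant current (ca. 0.2–0.3 A cm−2), 4 (ca. 5 equiv, part of it fed in portions), KOH (ca. 5 mol % of total acid), MeOH, 45–50 °C, polarity reversed at intervals; stopped while still weakly acidic
Reagents that add atoms: none
Why: Mixed (crossed) Kolbe electrolysis: at the platinum anode the carboxylates of 3 and 4 each lose one electron and then CO2, which gives the primary radicals 6 and 5 in high local concentration at the electrode surface, where they combine to form the C11–C12 bond while protons are reduced to hydrogen at the cathode. The closest known reaction type is the classical anodic cross-coupling of a fatty acid and a half ester of a diacid, the standard electrochemical chain extension of fatty acids. No ring is closed and no stereocentre is formed. The selectivity needed is cross- over homo-coupling; both radicals are unhindered primary alkyl radicals of like reactivity, so the outcome is statistical, and the cheap acid 4 is therefore used in large excess so that nearly every radical 6 meets a radical 5, while the three product classes (hydrocarbon, monoester, diester) differ in polarity and should separate on silica. High current density, smooth platinum and an only partly neutralised, weakly acidic medium favour the one-electron radical path over further oxidation to the cation (Hofer–Moest path), which unstabilised primary radicals resist in any case. The carboxylate layer on the anode should shield the phenyl ring and the benzylic CH2 from oxidation, and ending the electrolysis while free acid remains prevents build-up of alkoxide and thus methanolysis of the phenethyl ester.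

Compound list
1 | dodecanedioic acid | OC(=O)CCCCCCCCCCC(=O)O | starting material
2 | 2-phenylethanol | OCCc1ccccc1 | starting material
3 | 12-oxo-12-(2-phenylethoxy)dodecanoic acid (mono(2-phenylethyl) dodecanedioate) | OC(=O)CCCCCCCCCCC(=O)OCCc1ccccc1 | intermediate
4 | tetradecanoic acid (myristic acid) | CCCCCCCCCCCCCC(=O)O | starting material
5 | tridecyl radical | CCCCCCCCCCCC[CH2] | intermediate
6 | 11-oxo-11-(2-phenylethoxy)undecyl radical | [CH2]CCCCCCCCCC(=O)OCCc1ccccc1 | intermediate
7 | 2-phenylethyl tetracosanoate (phenylethyl n-tetracosanoate) | CCCCCCCCCCCCCCCCCCCCCCCC(=O)OCCc1ccccc1 | target

Total step count: 2
Longest linear sequence: 2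

Steps most likely to fail (the route has only two steps, so both are ranked)

1. Step 2.
- **What may go wrong:** Each radical may couple with its own kind rather than with the other. Waxy products may passivate the electrodes. Radicals may be over-oxidised to cations. The ester may undergo methanolysis if the electrolyte drifts alkaline.
- **Fallback:** A polar, copper-catalysed sp3–sp3 coupling replaces the radical dimerisation. It sets out from 2 and comes back at 7. Compound 2 is esterified with commercial 11-bromoundecanoic acid F1 (p-TsOH cat., toluene, Dean–Stark) to give 2-phenylethyl 11-bromoundecanoate F2. Commercial 1-bromotridecane F3 is converted with Mg in THF into tridecylmagnesium bromide F4. This is added slowly to F2 in THF–NMP at 0 °C with catalytic Li2CuCl4. The fast copper-catalysed displacement of the primary bromide forms the same C11–C12 bond without a statistical factor and should outrun addition to the ester carbonyl.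

2. Step 1.
- **What may go wrong:** Both carboxyl groups may be esterified, and the half ester may separate poorly from diacid and neutral material.
- **Fallback:** A pre-differentiated diacid replaces the statistical desymmetrisation. It sets out from 2 and comes back at 3. Commercial 12-(tert-butoxy)-12-oxododecanoic acid F5 is coupled with 2 by Steglich esterification (DCC, DMAP cat., CH2Cl2) to give 1-tert-butyl 12-(2-phenylethyl) dodecanedioate F6. TFA in CH2Cl2 then cleaves only the tert-butyl ester, and the primary phenethyl ester is stable to these conditions.

Further compounds
F1 | step 2 | 11-bromoundecanoic acid | OC(=O)CCCCCCCCCCBr
F2 | step 2 | 2-phenylethyl 11-bromoundecanoate | BrCCCCCCCCCCC(=O)OCCc1ccccc1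
F3 | step 2 | 1-bromotridecane | CCCCCCCCCCCCCBr
F4 | step 2 | tridecylmagnesium bromide | CCCCCCCCCCCCC[Mg]Br
F5 | step 1 | 12-(tert-butoxy)-12-oxododecanoic acid | CC(C)(C)OC(=O)CCCCCCCCCCC(=O)O
F6 | step 1 | 1-tert-butyl 12-(2-phenylethyl) dodecanedioate | CC(C)(C)OC(=O)CCCCCCCCCCC(=O)OCCc1ccccc1
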